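**Direct plan and its weak points**

A direct plan would make the open-chain α-ketoaldehyde amide A1 from a terminal alkene by dihydroxylation and diol oxidation. It would then condense A1 with urea (A2) under acid, so that all four aminal C–N bonds form in one cascade to racemic A3, and separate the enantiomers of A3 on a chiral column.
- **Weakest, the acid cascade A1 + A2 → A3.** Four C–N bonds would have to form in one fixed order. Meanwhile glyoxal–urea adducts collapse irreversibly to hydantoins (here A4), excess urea can cap the dicarbonyl twice (glycoluril type), and the pyrrole can close through C3 instead of N1.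
- **Second, the resolution of A3.** The absolute configuration would never be set. The last step would discard half of the most advanced material.
- **Third, the oxidation of the terminal 1,2-diol to A1.** The ketoaldehyde would be hydrated and would oligomerise, and its own amide N–H would already add to the ketone. It could only be used crude, so the cascade would start from an undefined mixture.

**Retrosynthetic overview**

- **Locants and feature used.** C6 is the aminal CH and C10 the quaternary aminal carbon. The rings are A (pyrrole), B (pyrazinone), C (pyrrolidine) and D (imidazolidinone). C10 carries the amide N and the ring-C CH2 exactly as Cα of proline does, and the ring-D carbonyl sits one nitrogen away from C10. That is where the proline carboxyl carbon lands after a C→N 1,2-shift.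
- **Key disconnection.** C10–N(urea) goes back to C10–CO2H (Curtius), the urea C(=O)–NH2 bond to ammonia, and both C6–N bonds to a C6 dimethyl acetal. The precursor is a monocyclic N-acyl-α-(dimethoxymethyl)proline with one stereocentre.
- **Second disconnection.** The C6–C10 bond is made by C-formylation of the enolate of the L-proline/pivalaldehyde N,O-acetal, with self-regeneration of the stereocentre (net retention).
- **Ring order.** Rings A and C are bought (pyrrole acid, L-proline). Ring D and then ring B close last, both in the key step.
- **How the design avoids the weak steps.** C10 is never a ketone or a planar cation, and two stereoretentive events carry the L-proline configuration into it, so no resolution is needed. One urea nitrogen comes from azide and one from ammonia, so no urea/dicarbonyl chemistry (hydantoin, double capping) can occur. C6 travels as a stable acetal instead of a ketoaldehyde.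

Key step: step 6

Assumption: the SMILES (C10 = R, C6 = S) is taken as the natural (−)-enantiomer. By CIP analysis it maps onto L-proline when H-α is replaced by C6 and CO2H by N, both with retention.

**Route**

Step 1
Reactants: 1 L-proline; 2 pivalaldehyde
Product: 3 (3R,7aS)-3-tert-butyltetrahydro-1H,3H-pyrrolo[1,2-c]oxazol-1-one (bicyclic N,O-acetal lactone, tert-butyl cis to H-7a)
Conditions: cat. TFA, pentane, reflux, Dean–Stark trap
Reagents that add atoms: none
Why: Acid-catalysed condensation of the amino acid with the aldehyde (oxazolidin-5-one formation) should give the cis-fused bicycle as one diastereomer under thermodynamic control, with the tert-butyl group on the convex face cis to H-7a, so that the new acetal centre stores the L-proline configuration.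

Step 2
Reactants: 3; 4 methyl formate
Product: 5 (3R,7aR)-3-tert-butyl-1-oxotetrahydro-1H,3H-pyrrolo[1,2-c]oxazole-7a(5H)-carbaldehyde (CHO in the place of H-7a, cis to tert-butyl)
Conditions: LDA, THF, −78 °C; then 4, −78 → −40 °C; AcOH quench
Reagents that add atoms: none
Why: Self-regeneration of the stereocentre: the lithium enolate is planar at C7a but keeps the acetal centre, and the crossed Claisen C-formylation should occur on the convex face cis to the tert-butyl group, so that CHO replaces H with net retention and forms the C6–C10 bond at a centre that has no α-hydrogen left to epimerise.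

Step 3
Reactants: 5
Product: 6 methyl (2R)-2-(dimethoxymethyl)pyrrolidine-2-carboxylate
Conditions: HC(OMe)3, HCl/MeOH, reflux; aq. NaHCO3 work-up
Reagents that add atoms: trimethyl orthoformate, COC(OC)OC; methanol, CO
Why: The aldehyde should first be trapped as its dimethyl acetal (acetalisation with orthoformate as water scavenger, which blocks retro-Claisen loss and β-formyl-acid decarboxylation), after which acid methanolysis of the N,O-acetal lactone releases pivalaldehyde, the free N–H and the methyl ester without touching the quaternary centre.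

Step 4
Reactants: 6; 7 4,5-dibromo-1H-pyrrole-2-carboxylic acid
Product: 9 methyl (2R)-1-(4,5-dibromo-1H-pyrrole-2-carbonyl)-2-(dimethoxymethyl)pyrrolidine-2-carboxylate, via 4,5-dibromo-1H-pyrrole-2-carbonyl chloride 8 (not isolated)
Conditions: 7, (COCl)2, cat. DMF, CH2Cl2, 0 °C → rt, evaporate; then 6, Et3N, CH2Cl2, 0 °C → rt
Reagents that add atoms: oxalyl chloride, O=C(Cl)C(=O)Cl (chlorine of 8 only)
Why: Amide formation with an acid chloride, which under amine base reacts through the small ketene-like azafulvenone and should therefore acylate even this hindered α,α-disubstituted pyrrolidine, while ester, acetal and C–Br bonds are inert and no stereocentre is involved.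

Step 5
Reactants: 9
Product: 10 (2R)-1-(4,5-dibromo-1H-pyrrole-2-carbonyl)-2-(dimethoxymethyl)pyrrolidine-2-carboxylic acid
Conditions: LiOH·H2O, THF/MeOH/H2O, 45 °C; then 1 M HCl to pH 4, 0 °C
Reagents that add atoms: lithium hydroxide, [Li+].[OH-]
Why: Saponification (BAc2), helped by reversible attack of the pyrrolide nitrogen on the neighbouring ester to give an N-acylpyrrole that hydroxide opens at the azolide carbonyl; acetal, tertiary amide and C–Br bonds tolerate base and the quaternary centre cannot epimerise.

Step 6
Reactants: 10
Product: 14 (−)-dibromophakellstatin (C10 R, C6 S), via (2R)-1-(4,5-dibromo-1H-pyrrole-2-carbonyl)-2-(dimethoxymethyl)pyrrolidine-2-carbonyl azide 11 (not isolated), via (4,5-dibromo-1H-pyrrol-2-yl)[(2S)-2-(dimethoxymethyl)-2-isocyanatopyrrolidin-1-yl]methanone 12 (not isolated), via 1-[(2R)-1-(4,5-dibromo-1H-pyrrole-2-carbonyl)-2-(dimethoxymethyl)pyrrolidin-2-yl]urea 13 (not isolated)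
Conditions: DPPA, Et3N, PhMe, rt then 85 °C; NH3 (0.5 M in dioxane), 0 °C; evaporate; TFA/CH2Cl2 1:1, rt → 40 °C
Reagents that add atoms: diphenylphosphoryl azide, [N-]=[N+]=NP(=O)(Oc1ccccc1)Oc1ccccc1; ammonia, N
Why: DPPA turns the hindered acid into acyl azide 11, which on heating loses N2 with a concerted 1,2-shift of C10 from carbon to nitrogen (Curtius rearrangement), so the former proline carboxyl carbon becomes the carbonyl of isocyanate 12 (the descriptor changes by CIP ranking only) and, after addition of ammonia, of urea 13. The closest known reaction types are the Curtius degradation of N-acyl α,α-disubstituted amino acids to gem-diamino derivatives and the intramolecular α-ureidoalkylation (N-acyliminium cyclisation). In TFA the acetal ionises, the terminal urea NH2 closes ring D (5-exo-trig on the oxocarbenium ion), loss of the second methanol gives the cyclic N-acyliminium ion at C6, and pyrrole N1 closes ring B (6-exo-trig). C10 is fixed by the strict retention of the migrating carbon, and C6 by the tether: N1 hangs from the amide nitrogen on C10 and can reach only the iminium face that gives the cis B/D fusion (6S). The step needs N1 rather than C3 of the pyrrole to attack and C10 not to ionise: C3 lies between the acyl group and a bromine and is strongly deactivated, a cation at C10 would sit next to the acetal or iminium carbon and is disfavoured, and C10 bears no hydrogen, so no enamide can form. Capture of the activated acyl group or of 12 by the pyrrole N–H would only give acyl or carbamoyl azolides, which azide and ammonia should re-open.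

**Compound list**

1 | L-proline | OC(=O)[C@@H]1CCCN1 | starting material
2 | pivalaldehyde | CC(C)(C)C=O | starting material
3 | (3R,7aS)-3-tert-butyltetrahydro-1H,3H-pyrrolo[1,2-c]oxazol-1-one | O=C1O[C@H](C(C)(C)C)N2CCC[C@@H]12 | intermediate
4 | methyl formate | COC=O | starting material
5 | (3R,7aR)-3-tert-butyl-1-oxotetrahydro-1H,3H-pyrrolo[1,2-c]oxazole-7a(5H)-carbaldehyde | O=C1O[C@H](C(C)(C)C)N2CCC[C@@]12C=O | intermediate
6 | methyl (2R)-2-(dimethoxymethyl)pyrrolidine-2-carboxylate | C1C[C@](C(OC)OC)(NC1)C(=O)OC | intermediate
7 | 4,5-dibromo-1H-pyrrole-2-carboxylic acid | OC(=O)c1cc(Br)c(Br)[nH]1 | starting material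
8 | 4,5-dibromo-1H-pyrrole-2-carbonyl chloride | ClC(=O)c1cc(Br)c(Br)[nH]1 | intermediate
9 | methyl (2R)-1-(4,5-dibromo-1H-pyrrole-2-carbonyl)-2-(dimethoxymethyl)pyrrolidine-2-carboxylate | C1C[C@](C(OC)OC)(N(C1)C(=O)c2cc(Br)c(Br)[nH]2)C(=O)OC | intermediate
10 | (2R)-1-(4,5-dibromo-1H-pyrrole-2-carbonyl)-2-(dimethoxymethyl)pyrrolidine-2-carboxylic acid | C1C[C@](C(OC)OC)(N(C1)C(=O)c2cc(Br)c(Br)[nH]2)C(=O)O | intermediate
11 | (2R)-1-(4,5-dibromo-1H-pyrrole-2-carbonyl)-2-(dimethoxymethyl)pyrrolidine-2-carbonyl azide | C1C[C@](C(OC)OC)(N(C1)C(=O)c2cc(Br)c(Br)[nH]2)C(=O)N=[N+]=[N-] | intermediate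
12 | (4,5-dibromo-1H-pyrrol-2-yl)[(2S)-2-(dimethoxymethyl)-2-isocyanatopyrrolidin-1-yl]methanone | C1C[C@](C(OC)OC)(N(C1)C(=O)c2cc(Br)c(Br)[nH]2)N=C=O | intermediate
13 | 1-[(2R)-1-(4,5-dibromo-1H-pyrrole-2-carbonyl)-2-(dimethoxymethyl)pyrrolidin-2-yl]urea | C1C[C@](C(OC)OC)(N(C1)C(=O)c2cc(Br)c(Br)[nH]2)NC(N)=O | intermediate
14 | (−)-dibromophakellstatin | O=C1N[C@H]2n3c(cc(Br)c3Br)C(=O)N3CCC[C@]23N1 | target

**Step count and risks**

Total step count: 6. Longest linear sequence: 6 (from L-proline).

Steps most likely to fail:

1. **Step 6.**
   - What may go wrong: the still open C10 aminal may ionise in strong acid, which would erode enantiopurity. The acyliminium ion may also be attacked by pyrrole C3 instead of N1.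
   - Fallback (the cationic closure is replaced by an anionic one), from 13 back to 14: 13 would be isolated after the ammonia stage. Its acetal would be opened with mild aqueous acid (PPTS, acetone/H2O, 50 °C) only as far as the ring-D carbinol (5R)-6-(4,5-dibromo-1H-pyrrole-2-carbonyl)-4-hydroxy-1,3,6-triazaspiro[4.4]nonan-2-one F1. Acetylation (Ac2O, pyridine) would give (5R)-6-(4,5-dibromo-1H-pyrrole-2-carbonyl)-2-oxo-1,3,6-triazaspiro[4.4]nonan-4-yl acetate F2. Treatment with DBU in MeCN would cause E1cB loss of acetate to the neutral cyclic N-acylimine, to which the pyrrolide should add through N1 to give 14.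

2. **Step 3.**
   - What may go wrong: cleavage of the hindered N,O-acetal lactone may stall. The formyl carbon may also be lost (retro-Claisen cleavage or decarboxylation) before it is masked.
   - Fallback (ester, acid and Curtius are replaced by amide and Hofmann), from 5 back to 12: 5 would only be acetalised (HC(OMe)3, cat. TsOH, MeOH, rt) to (3R,7aR)-3-tert-butyl-7a-(dimethoxymethyl)tetrahydro-1H,3H-pyrrolo[1,2-c]oxazol-1-one F3. The activated lactone would be opened with ammonia (7 M NH3/MeOH, sealed tube) to (2R)-2-(dimethoxymethyl)pyrrolidine-2-carboxamide F4. Acylation with 8 (Et3N, CH2Cl2) would give (2R)-1-(4,5-dibromo-1H-pyrrole-2-carbonyl)-2-(dimethoxymethyl)pyrrolidine-2-carboxamide F5. A Hofmann rearrangement with PhI(OAc)2 in MeCN would then give isocyanate 12 with the same retention.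

3. **Step 5.**
   - What may go wrong: the neopentyl-type ester may resist hydroxide. On later activation of the acid under base, the pyrrole N–H may intercept the acyl group.
   - Fallback (acyl azide made under acidic conditions), from 9 back to 11: hydrazinolysis (N2H4·H2O, EtOH, reflux) would give (2R)-1-(4,5-dibromo-1H-pyrrole-2-carbonyl)-2-(dimethoxymethyl)pyrrolidine-2-carbohydrazide F6. Nitrosation with tert-butyl nitrite and HCl in dioxane at −20 °C would give acyl azide 11 in a medium in which the pyrrole N–H is not nucleophilic.

**Further compounds**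

F1 | step 6 | (5R)-6-(4,5-dibromo-1H-pyrrole-2-carbonyl)-4-hydroxy-1,3,6-triazaspiro[4.4]nonan-2-one (mixture at C4) | C1C[C@]2(C(O)NC(=O)N2)N(C1)C(=O)c3cc(Br)c(Br)[nH]3
F2 | step 6 | (5R)-6-(4,5-dibromo-1H-pyrrole-2-carbonyl)-2-oxo-1,3,6-triazaspiro[4.4]nonan-4-yl acetate (mixture at C4) | C1C[C@]2(C(OC(C)=O)NC(=O)N2)N(C1)C(=O)c3cc(Br)c(Br)[nH]3
F3 | step 3 | (3R,7aR)-3-tert-butyl-7a-(dimethoxymethyl)tetrahydro-1H,3H-pyrrolo[1,2-c]oxazol-1-one | O=C1O[C@H](C(C)(C)C)N2CCC[C@@]12C(OC)OC
F4 | step 3 | (2R)-2-(dimethoxymethyl)pyrrolidine-2-carboxamide | C1C[C@](C(OC)OC)(NC1)C(N)=O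
F5 | step 3 | (2R)-1-(4,5-dibromo-1H-pyrrole-2-carbonyl)-2-(dimethoxymethyl)pyrrolidine-2-carboxamide | C1C[C@](C(OC)OC)(N(C1)C(=O)c2cc(Br)c(Br)[nH]2)C(N)=O
F6 | step 5 | (2R)-1-(4,5-dibromo-1H-pyrrole-2-carbonyl)-2-(dimethoxymethyl)pyrrolidine-2-carbohydrazide | C1C[C@](C(OC)OC)(N(C1)C(=O)c2cc(Br)c(Br)[nH]2)C(=O)NN
A1 | direct plan | 4,5-dibromo-N-(4,5-dioxopentyl)-1H-pyrrole-2-carboxamide | O=CC(=O)CCCNC(=O)c1cc(Br)c(Br)[nH]1
A2 | direct plan | urea | NC(N)=O
A3 | direct plan | (±)-dibromophakellstatin (racemate; relative configuration shown) | O=C1N[C@H]2n3c(cc(Br)c3Br)C(=O)N3CCC[C@]23N1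
A4 | direct plan | 4,5-dibromo-N-[3-(2,5-dioxoimidazolidin-4-yl)propyl]-1H-pyrrole-2-carboxamide (racemic) | O=C1NC(=O)C(CCCNC(=O)c2cc(Br)c(Br)[nH]2)N1
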